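**Plan**
- Retrosynthesis: the chain is cut at C15–C16 (allylic bromide plus the sulfonyl-stabilised carbanion of an 8-oxygenated geranyl unit) and at C13=C14 (Wittig on a C13 aldehyde). The C8 carbinol is traced back through an exocyclic C8=CH2 alkene to a C8 ketone.
- The core is then cut at C10–CH3 and C9–C11. C10 is a quaternary carbon whose methyl is cis to C5–H, and it sits in ring B next to the chain-bearing C9 and the oxygenated C8. This array is the retron of a ring B enone C8(=O)–C9=C10 that takes up methyl at C10 and allyl at C9.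
- Rings A and B both come from 6-methoxy-2-tetralone (gem-dimethylation, asymmetric reduction, Birch reduction, hydrolysis); no ring is formed later.
- Forward: tetralone → enone → conjugate methylation/allylation → C8 methylenation → allyl to C13 aldehyde → (E)-enoate → C8 epoxide → hydride opening → allylic bromide → sulfone coupling and desulfonylation → desilylation, acetylation, C3 oxidation.
- Stereochemistry: C3 from the CBS reduction; C5 by equilibration against C3; C10 by cuprate attack on the face of C5–H; C9 by equilibration next to the C8 ketone; C8 by epoxidation anti to the C10 methyl; alkene geometry from a stabilised ylide, SeO2 oxidation and geranyl bromide.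

Key step: step 5

Assumption: the configuration written for the target is a cis-fused decalin (C5–H, C10–CH3, the C9 chain and C8–CH3 on one face, C8–OH on the other), and the route is aimed at exactly this stereoisomer. Decalin locants are C1–C10 (C3 oxygen, C4 gem-dimethyl, C8 carbinol, C9 chain, C10 angular methyl); chain carbons run C11 to C23 from C9 to the acetoxymethylene carbon, and the methylene carbon attached to C8 is called C17. β is the face of the C10 methyl, α the opposite face.

Step 1
Reactants: 1 6-methoxy-2-tetralone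
Product: 3 6-methoxy-1,1-dimethyl-3,4-dihydronaphthalen-2(1H)-one, via monomethyl ketone 2 (not isolated)
Conditions: NaH (2.5 equiv), MeI (3 equiv), THF, 0 °C → rt
Reagents that add atoms: iodomethane, CI
Why: Double enolate C-alkylation: C1 is both benzylic and α to the ketone, so it is deprotonated and methylated twice in preference to C3, and the resulting quaternary carbon blocks further reaction there.

Step 2
Reactants: 3 6-methoxy-1,1-dimethyl-3,4-dihydronaphthalen-2(1H)-one
Product: 4 (R)-6-methoxy-1,1-dimethyl-1,2,3,4-tetrahydronaphthalen-2-ol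
Conditions: (S)-2-methyl-CBS-oxazaborolidine [(S)-1-methyl-3,3-diphenyltetrahydro-1H,3H-pyrrolo[1,2-c][1,3,2]oxazaborole] (10 mol %), BH3·SMe2, THF, −20 → 0 °C; aq. NH4Cl
Reagents that add atoms: none
Why: Corey–Bakshi–Shibata reduction: the ketone lies between a quaternary benzylic carbon and a methylene group, a large/small pair the oxazaborolidine–borane complex differentiates well, and the (S)-catalyst should deliver hydride to the face that gives the (R)-carbinol (C3 of the target numbering), the only stereocentre set by a chiral reagent.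

Step 3
Reactants: 4 (R)-6-methoxy-1,1-dimethyl-1,2,3,4-tetrahydronaphthalen-2-ol
Product: 7 (4aS,6R)-6-hydroxy-5,5-dimethyl-4,4a,5,6,7,8-hexahydronaphthalen-2(3H)-one, via Birch enol ether 5 (not isolated), via deconjugated enone 6 (not isolated)
Conditions: Li, NH3 (l), t-BuOH, THF, −78 → −33 °C; evaporate NH3; 3 M HCl, THF, rt → 45 °C
Reagents that add atoms: water, O
Why: Birch reduction of the anisole ring gives the 1-methoxy-1,4-diene 5, aqueous acid hydrolyses the enol ether to the β,γ-unsaturated ketone 6 and moves the alkene into conjugation, and the new C5 stereocentre, formed reversibly through the dienol, should settle on the diastereomer whose ring A chair keeps the C3 hydroxyl equatorial (C3–H and C5–H cis), the minor C5 epimer being removed by crystallisation and returned to the same acid equilibrium.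

Step 4
Reactants: 7 (4aS,6R)-6-hydroxy-5,5-dimethyl-4,4a,5,6,7,8-hexahydronaphthalen-2(3H)-one
Product: 8 (4aS,6R)-6-[(tert-butyldimethylsilyl)oxy]-5,5-dimethyl-4,4a,5,6,7,8-hexahydronaphthalen-2(3H)-one
Conditions: TBSCl, imidazole, DMF, 45 °C
Reagents that add atoms: tert-butyldimethylsilyl chloride, CC(C)(C)[Si](C)(C)Cl
Why: Standard silylation of a secondary alcohol, which protects C3–OH from the organometallic reagents to come and, being large and equatorial, holds ring A in the chair on which the later stereocontrol relies.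

Step 5
Reactants: 8 (4aS,6R)-6-[(tert-butyldimethylsilyl)oxy]-5,5-dimethyl-4,4a,5,6,7,8-hexahydronaphthalen-2(3H)-one; 9 allyl bromide
Product: 12 (1R,4aS,6R,8aS)-6-[(tert-butyldimethylsilyl)oxy]-5,5,8a-trimethyl-1-(prop-2-en-1-yl)octahydronaphthalen-2(1H)-one, via lithium enolate 10 (not isolated), via C9-epimeric ketone 11 (not isolated)
Conditions: Me2CuLi (from MeLi and CuI), Et2O, −20 → 0 °C; then THF, HMPA, allyl bromide, −30 °C → rt; aq. NH4Cl/NH3; crude product: NaOMe (cat.), MeOH, rt
Reagents that add atoms: lithium dimethylcuprate, [Li+].C[Cu-]C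
Why: The cuprate forms a d–π* complex with enone 8 and transfers methyl to C10 through a β-cuprio enolate of trivalent copper and reductive elimination, leaving the regiodefined C8(9) lithium enolate 10, which is C-allylated at C9 by SN2 attack on allyl bromide in the presence of HMPA; the closest known reaction type is conjugate addition of lithium dialkylcuprates to 4,4a,5,6,7,8-hexahydro-2(3H)-naphthalenones with trapping of the enolate by an allylic halide. No ring is closed, and the two new bonds (C10–CH3 and C9–C11) flank the former C9=C10 alkene. The C10 stereocentre is set by attack on the enone face that carries C5–H, because the axial methyl on C4 lies 1,3 to C10 on the other face of ring A and because octalones of this type take up cuprate carbon cis to the ring-fusion hydrogen. The C9 stereocentre is set thermodynamically: whatever share of epimer 11 the kinetic alkylation leaves, methoxide equilibration through the C8 enolate should collect the material as 12, in which the allyl group is equatorial on ring B and cis to the C10 methyl, whereas 11 would have to place it axial underneath ring A or flip ring A so that the C3 silyl ether becomes axial. The step needs 1,4- over 1,2-addition, C- over O-alkylation and no enolate transposition to C7, which the soft cuprate, the lithium counter-ion with a reactive allylic halide and the low alkylation temperature should secure.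

Step 6
Reactants: 12 9β-allyl decal-8-one (key-step product)
Product: 13 9β-allyl-3α-(tert-butyldimethylsilyloxy)-4,4,10β-trimethyl-8-methylidene-5β-decalin
Conditions: Ph3PCH3Br, KOtBu, toluene, 90 °C
Reagents that add atoms: methyltriphenylphosphonium bromide, C[P+](c1ccccc1)(c1ccccc1)c1ccccc1.[Br-]
Why: Wittig methylenation of a hindered, enolisable ketone with excess ylide at elevated temperature, the basic medium being able only to drive C9 further toward the equatorial epimer already present.

Step 7
Reactants: 13 9β-allyl-8-methylidene decalin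
Product: 15 9β-(3-hydroxypropyl)-3α-(tert-butyldimethylsilyloxy)-4,4,10β-trimethyl-8-methylidene-5β-decalin, via alkyldisiamylborane 14 (not isolated)
Conditions: Sia2BH (from BH3·SMe2 and 2-methyl-2-butene), THF, 0 °C → rt; then NaOH, H2O2, 0 °C → rt
Reagents that add atoms: hydrogen peroxide, OO
Why: Hydroboration–oxidation with a bulky dialkylborane: disiamylborane adds anti-Markovnikov to the monosubstituted alkene of the allyl group much faster than to the 1,1-disubstituted exocyclic alkene at C8, which is flanked by C9 and shielded by the axial C10 methyl, so that only C13 is oxidised to the primary alcohol.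

Step 8
Reactants: 15 C13 primary alcohol
Product: 16 9β-(3-oxopropyl)-3α-(tert-butyldimethylsilyloxy)-4,4,10β-trimethyl-8-methylidene-5β-decalin (C13 aldehyde)
Conditions: Dess–Martin periodinane, NaHCO3, CH2Cl2, rt
Reagents that add atoms: none
Why: Dess–Martin oxidation stops at the aldehyde and leaves the silyl ether and the exocyclic alkene untouched.

Step 9
Reactants: 16 C13 aldehyde
Product: 17 ethyl (2E)-2-methyl-5-[3α-(tert-butyldimethylsilyloxy)-4,4,10β-trimethyl-8-methylidene-5β-decalin-9β-yl]pent-2-enoate
Conditions: Ph3P=C(CH3)CO2Et, toluene, 80 °C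
Reagents that add atoms: ethyl 2-(triphenylphosphoranylidene)propanoate, CCOC(=O)C(C)=P(c1ccccc1)(c1ccccc1)c1ccccc1
Why: Wittig olefination with a stabilised α-methyl ylide, which reacts under thermodynamic control and should give the (E)-trisubstituted enoate (C13=C14 with the C14 methyl), the ester carbon becoming C15.

Step 10
Reactants: 17 (E)-enoate with C8 exocyclic alkene
Product: 18 8α,17-epoxide of 17 (spiro-oxirane at C8 with oxygen α and CH2 β)
Conditions: mCPBA (1.1 equiv), NaHCO3, CH2Cl2, 0 °C
Reagents that add atoms: 3-chloroperbenzoic acid, O=C(OO)c1cccc(Cl)c1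
Why: Prilezhaev epoxidation: the electron-poor enoate alkene is inert to the peracid, so only the exocyclic alkene reacts, and the peracid should approach C8 from the α face, equatorial to ring B and anti to the axial C10 methyl that is 1,3 to it, which places the epoxide oxygen α as the C8 carbinol requires.

Step 11
Reactants: 18 epoxy enoate
Product: 20 (2E)-2-methyl-5-[3α-(tert-butyldimethylsilyloxy)-8α-hydroxy-4,4,8β,10β-tetramethyl-5β-decalin-9β-yl]pent-2-en-1-ol, via epoxy allylic alcohol 19 (not isolated)
Conditions: LiAlH4, THF, 0 → 40 °C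
Reagents that add atoms: none
Why: Hydride reduction: LiAlH4 reduces the enoate 1,2 to the allylic alcohol 19 and then opens the spiro-epoxide by SN2 attack at its unsubstituted CH2 carbon, which turns that carbon into the C8 methyl group and leaves the oxygen on C8 with its configuration untouched (8α-OH, 8β-CH3).

Step 12
Reactants: 20 C8,C15 diol
Product: 21 (2E)-1-bromo-2-methyl-5-[3α-(tert-butyldimethylsilyloxy)-8α-hydroxy-4,4,8β,10β-tetramethyl-5β-decalin-9β-yl]pent-2-ene (C15 allylic bromide)
Conditions: NBS, Me2S, CH2Cl2, −30 → 0 °C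
Reagents that add atoms: N-bromosuccinimide, O=C1CCC(=O)N1Br
Why: Corey–Kim halogenation: the sulfonium reagent activates only the primary allylic hydroxyl, which bromide displaces without allylic transposition or loss of (E)-geometry, while the hindered tertiary C8 alcohol does not react.

Step 13
Reactants: 22 geranyl bromide
Product: 23 geranyl phenyl sulfone [(2E)-3,7-dimethylocta-2,6-dien-1-yl phenyl sulfone]
Conditions: PhSO2Na, DMF, rt
Reagents that add atoms: sodium benzenesulfinate, [Na+].[O-]S(=O)c1ccccc1
Why: SN2 displacement of the primary allylic bromide by the sulfur atom of the sulfinate anion gives the allylic sulfone with the (E)-alkene unchanged.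

Step 14
Reactants: 23 geranyl phenyl sulfone
Product: 24 (2E,6E)-2,6-dimethyl-8-(phenylsulfonyl)octa-2,6-dien-1-ol
Conditions: SeO2 (cat.), t-BuOOH, salicylic acid (cat.), CH2Cl2, rt
Reagents that add atoms: tert-butyl hydroperoxide, CC(C)(C)OO (oxygen relayed by SeO2, O=[Se]=O)
Why: SeO2-catalysed allylic oxidation (ene reaction then [2,3]-sigmatropic shift) attacks the more electron-rich terminal alkene, the one next to the sulfone being deactivated, and oxidises the methyl group trans to the chain, which gives the (E)-allylic alcohol.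

Step 15
Reactants: 24 hydroxy sulfone
Product: 25 (2E,6E)-8-(tert-butyldimethylsilyloxy)-3,7-dimethylocta-2,6-dien-1-yl phenyl sulfone
Conditions: TBSCl, imidazole, CH2Cl2, rt
Reagents that add atoms: tert-butyldimethylsilyl chloride, CC(C)(C)[Si](C)(C)Cl
Why: Standard silylation protects the primary allylic alcohol against the organolithium base of the coupling.

Step 16
Reactants: 25 silyloxy geranyl sulfone; 21 C15 allylic bromide
Product: 27 C16-phenylsulfonyl coupling product (3α,23-bis-silyl ether with free 8α-OH; mixture of C16 epimers), via lithiated sulfone 26 (not isolated)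
Conditions: 25 (2.2 equiv), n-BuLi (2.1 equiv), THF, −78 °C; then 21, −78 → −30 °C
Reagents that add atoms: none
Why: Alkylation of a sulfonyl-stabilised allylic carbanion: the lithiated sulfone 26, far less basic than a tertiary alkoxide and used in excess so that the C8 alcohol can stay free, attacks the primary allylic bromide by SN2 at its α-carbon and forms the C15–C16 bond without touching either trisubstituted alkene, the configuration of the sulfonyl-bearing carbon being of no consequence.

Step 17
Reactants: 27 coupled sulfone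
Product: 28 3α,23-bis(tert-butyldimethylsilyl) ether of the (13E,17E,21E)-triene-3α,8α,23-triol
Conditions: PdCl2(dppp) (5 mol %; dppp = 1,3-bis(diphenylphosphino)propane), LiBHEt3, THF, 0 °C
Reagents that add atoms: none
Why: Palladium-catalysed reductive desulfonylation: zerovalent palladium, formed from PdCl2(dppp) and hydride, ionises the allylic sulfone to a π-allyl complex that takes up hydride at the less substituted terminus (C16), so the C17=C18 alkene should keep its position and (E)-geometry.

Step 18
Reactants: 28 bis-silyl ether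
Product: 30 (13E,17E,21E)-triene-3α,8α,23-triol with the 5β,9β-chain,10β-methyl decalin core, via C3 mono-silyl ether 29 (not isolated)
Conditions: TBAF, THF, rt → 60 °C
Reagents that add atoms: none
Why: Fluoride-mediated desilylation removes the primary allylic silyl ether at room temperature and the hindered C3 silyl ether on warming, under conditions to which the tertiary and allylic alcohols are stable.

Step 19
Reactants: 30 triol
Product: 31 23-O-acetyl-3α,8α-diol
Conditions: Ac2O (1.1 equiv), pyridine, CH2Cl2, 0 °C
Reagents that add atoms: acetic anhydride, CC(=O)OC(C)=O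
Why: Chemoselective acylation: with one equivalent of anhydride at low temperature the primary allylic alcohol is acetylated much faster than the secondary C3 alcohol next to the gem-dimethyl carbon or the tertiary C8 alcohol.

Step 20
Reactants: 31 23-O-acetyl-3α,8α-diol
Product: 32 target
Conditions: Dess–Martin periodinane, NaHCO3, CH2Cl2, rt
Reagents that add atoms: none
Why: Dess–Martin oxidation converts the only remaining oxidisable (secondary) alcohol into the C3 ketone, the tertiary alcohol and the allylic acetate being inert, and the new ketone has no stereocentre at an enolisable α-position.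

**Compound list**
1 | 6-methoxy-2-tetralone (6-methoxy-3,4-dihydronaphthalen-2(1H)-one) | COc1ccc2c(c1)CCC(=O)C2 | starting material
2 | 6-methoxy-1-methyl-3,4-dihydronaphthalen-2(1H)-one (racemic) | COc1ccc2c(c1)CCC(=O)C2C | intermediate
3 | 6-methoxy-1,1-dimethyl-3,4-dihydronaphthalen-2(1H)-one | COc1ccc2c(c1)CCC(=O)C2(C)C | intermediate
4 | (R)-6-methoxy-1,1-dimethyl-1,2,3,4-tetrahydronaphthalen-2-ol | COc1ccc2c(c1)CC[C@@H](O)C2(C)C | intermediate
5 | (R)-6-methoxy-1,1-dimethyl-1,2,3,4,5,8-hexahydronaphthalen-2-ol (Birch enol ether) | COC1=CCC2=C(C1)CC[C@@H](O)C2(C)C | intermediate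
6 | (R)-6-hydroxy-5,5-dimethyl-3,4,5,6,7,8-hexahydronaphthalen-2(1H)-one (β,γ-unsaturated ketone) | O=C1CCC2=C(C1)CC[C@@H](O)C2(C)C | intermediate
7 | (4aS,6R)-6-hydroxy-5,5-dimethyl-4,4a,5,6,7,8-hexahydronaphthalen-2(3H)-one | O=C1C=C2CC[C@@H](O)C(C)(C)[C@H]2CC1 | intermediate
8 | (4aS,6R)-6-[(tert-butyldimethylsilyl)oxy]-5,5-dimethyl-4,4a,5,6,7,8-hexahydronaphthalen-2(3H)-one (ring B enone, key-step precursor) | O=C1C=C2CC[C@@H](O[Si](C)(C)C(C)(C)C)C(C)(C)[C@H]2CC1 | intermediate
9 | allyl bromide | C=CCBr | starting material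
10 | lithium C8(9)-enolate of the 10β-methyl cis-decalone | [Li+].[O-]C1=C[C@@]2(C)CC[C@@H](O[Si](C)(C)C(C)(C)C)C(C)(C)[C@H]2CC1 | intermediate
11 | (1S,4aS,6R,8aS)-6-[(tert-butyldimethylsilyl)oxy]-5,5,8a-trimethyl-1-(prop-2-en-1-yl)octahydronaphthalen-2(1H)-one (9α-allyl epimer) | C=CC[C@H]1[C@@]2(C)CC[C@@H](O[Si](C)(C)C(C)(C)C)C(C)(C)[C@H]2CCC1=O | intermediate
12 | (1R,4aS,6R,8aS)-6-[(tert-butyldimethylsilyl)oxy]-5,5,8a-trimethyl-1-(prop-2-en-1-yl)octahydronaphthalen-2(1H)-one (cis-fused, 9β-allyl, 10β-methyl, 3α-silyloxy, 8-one) | C=CC[C@@H]1[C@@]2(C)CC[C@@H](O[Si](C)(C)C(C)(C)C)C(C)(C)[C@H]2CCC1=O | intermediate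
13 | 9β-allyl-3α-(tert-butyldimethylsilyloxy)-4,4,10β-trimethyl-8-methylidene-5β-decalin | C=CC[C@@H]1[C@@]2(C)CC[C@@H](O[Si](C)(C)C(C)(C)C)C(C)(C)[C@H]2CCC1=C | intermediate
14 | B-(C13-alkyl)bis(3-methylbutan-2-yl)borane derived from 13 | CC(C)C(C)B(CCC[C@@H]1[C@@]2(C)CC[C@@H](O[Si](C)(C)C(C)(C)C)C(C)(C)[C@H]2CCC1=C)C(C)C(C)C | intermediate
15 | 9β-(3-hydroxypropyl)-3α-(tert-butyldimethylsilyloxy)-4,4,10β-trimethyl-8-methylidene-5β-decalin | OCCC[C@@H]1[C@@]2(C)CC[C@@H](O[Si](C)(C)C(C)(C)C)C(C)(C)[C@H]2CCC1=C | intermediate
16 | 9β-(3-oxopropyl)-3α-(tert-butyldimethylsilyloxy)-4,4,10β-trimethyl-8-methylidene-5β-decalin | O=CCC[C@@H]1[C@@]2(C)CC[C@@H](O[Si](C)(C)C(C)(C)C)C(C)(C)[C@H]2CCC1=C | intermediate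
17 | ethyl (2E)-2-methyl-5-[3α-(tert-butyldimethylsilyloxy)-4,4,10β-trimethyl-8-methylidene-5β-decalin-9β-yl]pent-2-enoate | CCOC(=O)/C(C)=C/CC[C@@H]1[C@@]2(C)CC[C@@H](O[Si](C)(C)C(C)(C)C)C(C)(C)[C@H]2CCC1=C | intermediate
18 | 8α,17-epoxide of 17 (spiro-oxirane, oxygen α) | CCOC(=O)/C(C)=C/CC[C@@H]1[C@@]2(C)CC[C@@H](O[Si](C)(C)C(C)(C)C)C(C)(C)[C@H]2CC[C@@]13OC3 | intermediate
19 | (2E)-2-methyl-5-[8α,17-epoxy decalin-9β-yl]pent-2-en-1-ol (epoxy allylic alcohol) | OC/C(C)=C/CC[C@@H]1[C@@]2(C)CC[C@@H](O[Si](C)(C)C(C)(C)C)C(C)(C)[C@H]2CC[C@@]13OC3 | intermediate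
20 | (2E)-2-methyl-5-[3α-(tert-butyldimethylsilyloxy)-8α-hydroxy-4,4,8β,10β-tetramethyl-5β-decalin-9β-yl]pent-2-en-1-ol | OC/C(C)=C/CC[C@@H]1[C@@]2(C)CC[C@@H](O[Si](C)(C)C(C)(C)C)C(C)(C)[C@H]2CC[C@@]1(C)O | intermediate
21 | (2E)-1-bromo-2-methyl-5-[3α-(tert-butyldimethylsilyloxy)-8α-hydroxy-4,4,8β,10β-tetramethyl-5β-decalin-9β-yl]pent-2-ene | BrC/C(C)=C/CC[C@@H]1[C@@]2(C)CC[C@@H](O[Si](C)(C)C(C)(C)C)C(C)(C)[C@H]2CC[C@@]1(C)O | intermediate
22 | geranyl bromide [(2E)-1-bromo-3,7-dimethylocta-2,6-diene] | CC(C)=CCC/C(C)=C/CBr | starting material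
23 | geranyl phenyl sulfone | CC(C)=CCC/C(C)=C/CS(=O)(=O)c1ccccc1 | intermediate
24 | (2E,6E)-2,6-dimethyl-8-(phenylsulfonyl)octa-2,6-dien-1-ol | OC/C(C)=C/CC/C(C)=C/CS(=O)(=O)c1ccccc1 | intermediate
25 | (2E,6E)-8-(tert-butyldimethylsilyloxy)-3,7-dimethylocta-2,6-dien-1-yl phenyl sulfone | CC(C)(C)[Si](C)(C)OC/C(C)=C/CC/C(C)=C/CS(=O)(=O)c1ccccc1 | intermediate
26 | α-lithio derivative of 25 | CC(C)(C)[Si](C)(C)OC/C(C)=C/CC/C(C)=C/[CH-]S(=O)(=O)c1ccccc1.[Li+] | intermediate
27 | C16-phenylsulfonyl coupling product (3α,23-bis-silyl ether, 8α-OH, mixture of C16 epimers) | CC(C)(C)[Si](C)(C)OC/C(C)=C/CC/C(C)=C/C(C/C(C)=C/CC[C@@H]1[C@@]2(C)CC[C@@H](O[Si](C)(C)C(C)(C)C)C(C)(C)[C@H]2CC[C@@]1(C)O)S(=O)(=O)c1ccccc1 | intermediate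
28 | 3α,23-bis(tert-butyldimethylsilyl) ether of the (13E,17E,21E)-triene-3α,8α,23-triol | CC(C)(C)[Si](C)(C)OC/C(C)=C/CC/C(C)=C/CC/C(C)=C/CC[C@@H]1[C@@]2(C)CC[C@@H](O[Si](C)(C)C(C)(C)C)C(C)(C)[C@H]2CC[C@@]1(C)O | intermediate
29 | 3α-(tert-butyldimethylsilyl) ether of the triene-3α,8α,23-triol | OC/C(C)=C/CC/C(C)=C/CC/C(C)=C/CC[C@@H]1[C@@]2(C)CC[C@@H](O[Si](C)(C)C(C)(C)C)C(C)(C)[C@H]2CC[C@@]1(C)O | intermediate
30 | (13E,17E,21E)-triene-3α,8α,23-triol (5β-H, 9β-chain, 8β,10β-dimethyl) | OC/C(C)=C/CC/C(C)=C/CC/C(C)=C/CC[C@@H]1[C@@]2(C)CC[C@@H](O)C(C)(C)[C@H]2CC[C@@]1(C)O | intermediate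
31 | 23-O-acetyl derivative of triol 30 | CC(=O)OC/C(C)=C/CC/C(C)=C/CC/C(C)=C/CC[C@@H]1[C@@]2(C)CC[C@@H](O)C(C)(C)[C@H]2CC[C@@]1(C)O | intermediate
32 | target | CC(=O)OC/C(C)=C/CC/C(C)=C/CC/C(C)=C/CC[C@@H]1[C@@]2(C)CCC(=O)C(C)(C)[C@H]2CC[C@@]1(C)O | target

Total step count: 20 steps (17 on the main line, 3 for the sulfone fragment).
Longest linear sequence: 17 steps (steps 1–12 and 16–20, from 6-methoxy-2-tetralone).

**Steps most likely to fail**

Step 5. Methyl transfer to the hindered β,β-disubstituted enone may be incomplete, and proton exchange between the copper-containing enolate and ketone already formed may give non-allylated and doubly allylated material. The fallback separates the two bond formations and sets out from 8. Me2CuLi with Me3SiCl in THF at −78 °C (chlorosilane-accelerated conjugate addition) should give the C8(9) trimethylsilyl enol ether F1, which can be purified. MeLi in THF at 0 °C then releases the copper-free lithium enolate 10, which is allylated with 9 in THF/HMPA and equilibrated with NaOMe in MeOH as before. The route is rejoined at 12.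

Step 7. The borane may also attack the exocyclic C8 alkene, so chemoselectivity between the two terminal alkenes is lost. The fallback reverses the order of events and sets out from 13. One equivalent of mCPBA (NaHCO3, CH2Cl2, 0 °C) should epoxidise the more nucleophilic 1,1-disubstituted alkene first, from the α face, to give the 8α,17-epoxide with intact allyl group F2. With no competing alkene left, 9-BBN followed by NaOH/H2O2 gives the epoxy alcohol F3. Buffered Dess–Martin oxidation gives the epoxy aldehyde F4, and the same stabilised ylide gives the epoxy enoate. The route is rejoined at 18.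

Step 10. Facial selectivity of the peracid may be poor: if the cis-fused decalin reacts through its ring-flipped chair, in which the C10 methyl is equatorial on ring B, the β face of C8 is the open one and oxygen is delivered β.

Further compounds
F1 | step 5 | C8(9) trimethylsilyl enol ether of the 10β-methyl cis-decalone | C[Si](C)(C)OC1=C[C@@]2(C)CC[C@@H](O[Si](C)(C)C(C)(C)C)C(C)(C)[C@H]2CC1
F2 | step 7 | 9β-allyl-8α,17-epoxy-3α-(tert-butyldimethylsilyloxy)-4,4,10β-trimethyl-5β-decalin | C=CC[C@@H]1[C@@]2(C)CC[C@@H](O[Si](C)(C)C(C)(C)C)C(C)(C)[C@H]2CC[C@@]13OC3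
F3 | step 7 | 9β-(3-hydroxypropyl)-8α,17-epoxy-3α-(tert-butyldimethylsilyloxy)-4,4,10β-trimethyl-5β-decalin | OCCC[C@@H]1[C@@]2(C)CC[C@@H](O[Si](C)(C)C(C)(C)C)C(C)(C)[C@H]2CC[C@@]13OC3
F4 | step 7 | 9β-(3-oxopropyl)-8α,17-epoxy-3α-(tert-butyldimethylsilyloxy)-4,4,10β-trimethyl-5β-decalin | O=CCC[C@@H]1[C@@]2(C)CC[C@@H](O[Si](C)(C)C(C)(C)C)C(C)(C)[C@H]2CC[C@@]13OC3
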